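**Retrosynthetic overview**
- The N-oxide is cut back to the tertiary amine 2,5,6-tribromo-1-methylgramine (late N-oxidation).
- Key disconnection: the C2–Br bond and the whole CH2NMe2 arm are removed together, leading back to the lactam 5,6-dibromo-1-methyloxindole plus DMF. This is an interrupted, reductive Vilsmeier–Haack–Arnold bromoformylation and replaces the usual Mannich reaction plus C2 bromination of an indole.
- The dibromo-oxindole comes from 6-bromo-1-methyloxindole by bromination para to nitrogen (C5).
- Ring order: the benzene ring and the five-membered lactam are bought intact; the pyrrole ring is aromatised, not built, in the key step.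

Assumption: the target has no stereocentre (the N-oxide nitrogen carries two identical methyl groups), so no enantiocontrol is needed; 6-bromo-1-methylindolin-2-one is taken as a purchasable building block.

**Step 1**
Reactants: 1 6-bromo-1-methylindolin-2-one
Product: 2 5,6-dibromo-1-methylindolin-2-one
Conditions: NBS (1.05 equiv), MeCN, 0 °C to rt, dark
Reagents that add atoms: N-bromosuccinimide (NBS), O=C1CCC(=O)N1Br
Why: Electrophilic aromatic bromination with NBS goes to C5, which is para to the lactam nitrogen and ortho to the existing bromine, whereas C7 is crowded between N-methyl and Br and polar MeCN at low temperature disfavours bromination at the C3 methylene.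

**Step 2**
Reactants: 2 5,6-dibromo-1-methylindolin-2-one
Product: 5 1-(2,5,6-tribromo-1-methyl-1H-indol-3-yl)-N,N-dimethylmethanamine (2,5,6-tribromo-1-methylgramine), via aminomethylene oxindole 3 (not isolated), via iminium bromide 4 (not isolated)
Conditions: DMF (2.5 equiv), POBr3 (2.2 equiv), ClCH2CH2Cl, 0 °C, then 2, 70 °C, 3 h; cool to −20 °C, NaBH4 (excess), EtOH, to 0 °C; 2 M aq. NaOH work-up
Reagents that add atoms: N,N-dimethylformamide (DMF), CN(C)C=O; phosphoryl bromide (POBr3), O=P(Br)(Br)Br
Why: Proposed new method: the bromomethyleneiminium salt from DMF and POBr3 condenses at the acidic C3 methylene to give enaminone 3, O-phosphorylation of the lactam carbonyl followed by bromide addition–elimination aromatises it to the 2-bromoindol-3-ylmethyleneiminium salt 4, and hydride is then added to the exocyclic iminium carbon in place of the usual hydrolysis, so the closest known reactions are the Vilsmeier–Haack–Arnold haloformylation of oxindoles to 2-haloindole-3-carbaldehydes and the borohydride reduction of Vilsmeier iminium salts to (dimethylaminomethyl)arenes; no stereocentre is formed.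

**Step 3**
Reactants: 5 1-(2,5,6-tribromo-1-methyl-1H-indol-3-yl)-N,N-dimethylmethanamine
Product: 6 1-(2,5,6-tribromo-1-methyl-1H-indol-3-yl)-N,N-dimethylmethanamine N-oxide (2,5,6-tribromo-1-methylgramine N-oxide, CNP0603210.0)
Conditions: mCPBA (1.05 equiv), CH2Cl2, −20 to 0 °C; filtration through basic Al2O3 (CH2Cl2/MeOH)
Reagents that add atoms: 3-chloroperoxybenzoic acid (mCPBA), OOC(=O)c1cccc(Cl)c1
Why: Peracid N-oxidation of a tertiary amine (electrophilic oxygen transfer to the amine lone pair) is much faster than any attack on the electron-poor tribrominated indole, and no stereocentre arises because the nitrogen carries two identical methyl groups.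

**Compound list**
1 | 6-bromo-1-methylindolin-2-one | CN1C(=O)Cc2ccc(Br)cc21 | starting material
2 | 5,6-dibromo-1-methylindolin-2-one | CN1C(=O)Cc2cc(Br)c(Br)cc21 | intermediate
3 | 5,6-dibromo-3-[(dimethylamino)methylidene]-1-methylindolin-2-one (drawn as E; push–pull alkene, E/Z interconvert; not isolated) | CN(C)/C=C1/C(=O)N(C)c2cc(Br)c(Br)cc21 | intermediate
4 | [(2,5,6-tribromo-1-methyl-1H-indol-3-yl)methylidene]dimethyliminium bromide (not isolated) | C[N+](C)=Cc1c(Br)n(C)c2cc(Br)c(Br)cc12.[Br-] | intermediate
5 | 1-(2,5,6-tribromo-1-methyl-1H-indol-3-yl)-N,N-dimethylmethanamine | CN(C)Cc1c(Br)n(C)c2cc(Br)c(Br)cc12 | intermediate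
6 | 1-(2,5,6-tribromo-1-methyl-1H-indol-3-yl)-N,N-dimethylmethanamine N-oxide | Cn1c(Br)c(C[N+](C)(C)[O-])c2cc(Br)c(Br)cc21 | target

**Total step count:** 3
**Longest linear sequence:** 3 steps (fully linear)

**Steps most likely to fail, highest risk first**

Step 2. The hydride may attack C2 of the vinylogous amidinium 4 and expel bromide, the reduction may stall, or the product may be held as an amine–borane in the acidic, phosphorus-rich mixture. The fallback sets out from 2 and comes back at 5. The same DMF/POBr3 reaction in ClCH2CH2Cl is given the ordinary hydrolytic work-up (aq. NaOAc, rt), which releases the isolable 2,5,6-tribromo-1-methyl-1H-indole-3-carbaldehyde F2. A separate reductive amination of this aldehyde with Me2NH (2 M in THF), NaBH(OAc)3 and AcOH in ClCH2CH2Cl at rt then gives 5.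

Step 1. Bromination at the C3 methylene or at C7 could compete on this deactivated ring. The fallback sets out from 1 and comes back at 2. Compound 1 is brominated exhaustively with Br2 (3.3 equiv) in dry AcOH at rt to 50 °C, so that C3 is deliberately dibrominated along with C5, giving 3,3,5,6-tetrabromo-1-methylindolin-2-one F1. Zn dust in AcOH at rt then removes only the two C3 bromines and leaves both aryl bromides, giving 2.

Step 3. The protonated N-oxide can lose Me2NOH to an azafulvenium ion, undergo Meisenheimer rearrangement on warming, or be over-oxidised. The fallback sets out from 5 and comes back at 6, with no oxidant. Amine 5 is quaternised with MeI in MeCN/Et2O at rt to 1-(2,5,6-tribromo-1-methyl-1H-indol-3-yl)-N,N,N-trimethylmethanaminium iodide F3. This salt is treated with N,N-dimethylhydroxylamine (from its hydrochloride with K2CO3) in MeCN at 40 °C under an N2 sweep. The hydroxylamine is alkylated on nitrogen by the gramine-methiodide electrophile, trimethylamine is expelled, and deprotonation gives 6 directly.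

**Further compounds**
F1 | step 1 | 3,3,5,6-tetrabromo-1-methylindolin-2-one | CN1C(=O)C(Br)(Br)c2cc(Br)c(Br)cc21
F2 | step 2 | 2,5,6-tribromo-1-methyl-1H-indole-3-carbaldehyde | Cn1c(Br)c(C=O)c2cc(Br)c(Br)cc21
F3 | step 3 | 1-(2,5,6-tribromo-1-methyl-1H-indol-3-yl)-N,N,N-trimethylmethanaminium iodide | C[N+](C)(C)Cc1c(Br)n(C)c2cc(Br)c(Br)cc12.[I-]
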